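How much target stands after 50 h as catalyst goes from 3.0 mM to 12 mM?

common to all: starting material 0.60 M; partner 0.570 M; second substrate 0.120 M; time 50 h
- maple: catalyst 3.0 mM
- cedar: catalyst 6.0 mM
- ash: catalyst 12 mM

    starting material + partner + catalyst → catalyst + target (k1 = 12 M⁻² h⁻¹)
    catalyst + target → catalyst + over-reaction product (k2 = 1.9 M⁻¹ h⁻¹)
    second substrate + partner + catalyst → catalyst + second product (k3 = 170 M⁻² h⁻¹)

- [target] at the end for maple, cedar, ash, in this order
- how that number moves from the first to the last of them (falls, then rises / falls all the way / rises all the way / hardly changes / rises, then falls)

- "hardly changes" means that all values lie within two and a half points (for a concentration: within two and a half percent of the largest)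
- run time (maple): 50 h
- a step back or a flat step of under half a percent of the largest counts as no turn

Catalyst multiplies each step and comes back unchanged, so catalyst and time act as their product. My reckoning therefore folds them into the burn number, the rate constant of step 2 times catalyst times time, which counts the mean target lifetimes in a run (a pseudo-first-order loss): 0.285 for maple, 0.570 for cedar, 1.14 for ash.

In maple, second substrate has a half-life of 2.4 h against 34 h for starting material, so it takes its partner first. Partner, the limiting reagent, then serves 75.0% of the starting material, and the remaining 25.0% finds none.

Step 1 uses starting material and partner one for one, so their ratio, 1.33 at the outset, grows exponentially with the burn number times 0.947. That ratio gives the fraction made. Making slows as the ratio grows, so I let the made target feel on average 0.667 of the burn number, and target then stands at 34.3%, 38.0% and 31.1% of the starting material charged, which is 0.206 M, 0.228 M and 0.186 M. Read in this order, my row rises, then falls.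

Was one number enough? It places the flasks on one curve, but the height of that curve needs 0.947 and the surplus as well.

The forecast gives 0.212 M, 0.229 M and 0.176 M, shape rises, then falls, with “the maximum falling near the middle catalyst level”. Its ash value, 29.3% of the charge, lies below mine.

The simulation gives 0.212 M, 0.230 M and 0.177 M, shape rises, then falls. Ash ends with target at 29.4% of the charge, against my 31.1%. The row's turn reads 5.2 mM, a burn number of 0.496. Ash at 25.0 h has a burn number of 0.570, the same as cedar's 0.570 at 50.0 h, and target stands at 38.3% in ash then and 38.3% in cedar.

(The numbers of this flask were drawn at random within sensible limits; the rest is arithmetic.)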